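Plan
1. Retrosynthetic cuts in the carbocycle (2-oxaspiro[4.5]decane locants, spiro atom C5): after removing the C9=C10 unsaturation, the C5–C10 single bond and the C6=C7 double bond are cut together (Robinson retron), giving an oxolane-3-carbaldehyde and 1-methoxybut-3-en-2-one.
2. Enabling feature: C5 is the only quaternary atom of the dienone ring (C5–C10) and sits γ to the C8 carbonyl, its neighbour C6 is an unsubstituted CH and C7 carries OMe. C5/C6 therefore read as α-carbon/formyl carbon of an enolisable aldehyde and C7–C10 as a methoxymethyl vinyl ketone; the C1 and C4 substituents flanking C5 share one face of the oxolane (O2, C1, C3, C4, C5).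
3. Oxolane cuts: O2–C3 (benzylic C–O, cation capture), C1–C1′ (syn aldol of an aryloxyacetyl imide), C3–C4 (syn aldol); the formyl carbon comes from an exocyclic methylene (α-methylenation, later hydroboration/oxidation).
4. Forward order: two auxiliary-controlled aldols build the chain, acid closes the oxolane, the methylene becomes the aldehyde, the annulation builds the carbocycle, then dehydrogenation and global desilylation.
5. Stereochemistry: C4 from the (S)-auxiliary aldol; C1 and C1′ from the (R)-auxiliary aldol; C3 by thermodynamic control in the benzylic closure (aryl trans to both neighbours); C5 by substrate control (the enone enters anti to the C1 and C4 substituents).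

Key step: step 17

Remark: 1-methoxybut-3-en-2-one (29) is assumed to be purchasable (distilled before use); ArA = 3-methoxy-4-(triisopropylsilyloxy)phenyl, ArB = 2-methoxy-4-[3-(tert-butyldiphenylsilyloxy)propyl]phenyl, TBS = tert-butyldimethylsilyl.

Step 1
Reactants: 1 vanillin (4-hydroxy-3-methoxybenzaldehyde)
Product: 2 3-methoxy-4-(triisopropylsilyloxy)benzaldehyde
Conditions: i-Pr3SiCl, imidazole, DMF, rt
Reagents that add atoms: triisopropylsilyl chloride, CC(C)[Si](Cl)(C(C)C)C(C)C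
Why: Standard phenol silylation; the bulky aryl silyl ether should survive the later borohydride, acid, borane and amide-base steps and fall to fluoride at the end.

Step 2
Reactants: 3 (S)-4-benzyl-1,3-oxazolidin-2-one; 4 pent-4-enoyl chloride
Product: 5 (4S)-4-benzyl-3-(pent-4-enoyl)-1,3-oxazolidin-2-one
Conditions: Et3N, 4-(dimethylamino)pyridine (cat.), CH2Cl2, 0 °C → rt
Reagents that add atoms: none
Why: Amine-mediated N-acylation of the oxazolidinone installs the auxiliary for the first Evans aldol, the allyl group being the latent two-carbon aldehyde arm.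

Step 3
Reactants: 5 (4S)-4-benzyl-3-(pent-4-enoyl)-1,3-oxazolidin-2-one; 2 3-methoxy-4-(triisopropylsilyloxy)benzaldehyde
Product: 7 (4S)-4-benzyl-3-{(2S)-2-[(S)-hydroxy(ArA)methyl]pent-4-enoyl}-1,3-oxazolidin-2-one, via dibutylboron Z-enolate 6 (not isolated)
Conditions: Bu2BOTf, i-Pr2NEt, CH2Cl2, −78 → 0 °C; then 2, −78 → 0 °C; pH 7 buffer, MeOH, H2O2, 0 °C
Reagents that add atoms: none
Why: Evans syn aldol: the Z-boron enolate should add through a closed chair transition state on the face away from the benzyl group of the (S)-auxiliary, setting the acyl α-carbon (future C4) and a syn benzylic carbinol.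

Step 4
Reactants: 7 Evans syn aldol adduct
Product: 8 (1S,2R)-1-(ArA)-2-(prop-2-en-1-yl)propane-1,3-diol
Conditions: LiBH4, MeOH (1 equiv), THF, 0 °C
Reagents that add atoms: none
Why: Reductive removal of the auxiliary (LiBH4 attacks the exocyclic imide carbonyl) should give the primary alcohol that becomes the C4 hydroxymethyl group, with the auxiliary recovered.

Step 5
Reactants: 8 (1S,2R)-1-(ArA)-2-(prop-2-en-1-yl)propane-1,3-diol
Product: 9 (4S,5R)-4-(ArA)-2,2-dimethyl-5-(prop-2-en-1-yl)-1,3-dioxane (4,5-cis)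
Conditions: 2,2-dimethoxypropane, pyridinium p-toluenesulfonate (cat.), CH2Cl2, rt
Reagents that add atoms: 2,2-dimethoxypropane, COC(C)(C)OC
Why: Transketalisation ties the 1,3-diol into a six-membered acetonide, a temporary ring that masks the benzylic and primary hydroxyls until the oxolane is closed.

Step 6
Reactants: 9 (4S,5R)-4-(ArA)-2,2-dimethyl-5-(prop-2-en-1-yl)-1,3-dioxane
Product: 11 [(4S,5R)-4-(ArA)-2,2-dimethyl-1,3-dioxan-5-yl]acetaldehyde, via vicinal diol 10 (not isolated)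
Conditions: OsO4 (cat.), NaIO4, 2,6-lutidine, 1,4-dioxane/H2O (3:1), rt
Reagents that add atoms: osmium tetroxide, O=[Os](=O)(=O)=O (delivers the oxygen; reoxidised by sodium periodate, [Na+].[O-]I(=O)(=O)=O)
Why: Lemieux–Johnson cleavage (catalytic dihydroxylation, then periodate glycol cleavage) of the terminal alkene should give the one-carbon-shorter aldehyde without the arene oxidation that ozone could cause.

Step 7
Reactants: 11 [(4S,5R)-4-(ArA)-2,2-dimethyl-1,3-dioxan-5-yl]acetaldehyde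
Product: 12 2-[(4S,5R)-4-(ArA)-2,2-dimethyl-1,3-dioxan-5-yl]prop-2-enal
Conditions: CH2O (37% aq), pyrrolidine (10 mol%), propionic acid (10 mol%), i-PrOH, 45 °C
Reagents that add atoms: formaldehyde, C=O
Why: Amine/acid-catalysed Mannich condensation and elimination (organocatalytic α-methylenation of an aldehyde with an α-CH2 group) should install the exocyclic methylene, the one-carbon handle that later becomes the formyl carbon (C6 of the target).

Step 8
Reactants: 13 (R)-4-benzyl-1,3-oxazolidin-2-one; 14 bromoacetyl bromide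
Product: 16 (4R)-4-benzyl-3-(bromoacetyl)-1,3-oxazolidin-2-one, via lithium oxazolidinide 15 (not isolated)
Conditions: n-BuLi, THF, −78 °C; then 14, −78 → 0 °C
Reagents that add atoms: none
Why: N-acylation of the lithiated oxazolidinone; the acyl bromide should react far faster than the alkyl bromide.

Step 9
Reactants: 17 dihydroconiferyl alcohol (4-(3-hydroxypropyl)-2-methoxyphenol); 16 (4R)-4-benzyl-3-(bromoacetyl)-1,3-oxazolidin-2-one
Product: 18 (4R)-4-benzyl-3-{[4-(3-hydroxypropyl)-2-methoxyphenoxy]acetyl}-1,3-oxazolidin-2-one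
Conditions: K2CO3, acetone, rt
Reagents that add atoms: none
Why: Williamson ether synthesis: K2CO3 deprotonates only the phenol, whose phenoxide displaces the activated α-bromide while the aliphatic alcohol stays untouched.

Step 10
Reactants: 18 (4R)-4-benzyl-3-{[4-(3-hydroxypropyl)-2-methoxyphenoxy]acetyl}-1,3-oxazolidin-2-one
Product: 19 (4R)-4-benzyl-3-[(ArB-oxy)acetyl]-1,3-oxazolidin-2-one
Conditions: t-BuPh2SiCl, imidazole, CH2Cl2, rt
Reagents that add atoms: tert-butyl(chloro)diphenylsilane, CC(C)(C)[Si](Cl)(c1ccccc1)c1ccccc1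
Why: Standard silylation of the primary alcohol with the acid-stable tert-butyldiphenylsilyl group, chosen to survive the acid step 13.

Step 11
Reactants: 19 (4R)-4-benzyl-3-[(ArB-oxy)acetyl]-1,3-oxazolidin-2-one; 12 2-[(4S,5R)-4-(ArA)-2,2-dimethyl-1,3-dioxan-5-yl]prop-2-enal
Product: 21 (4R)-4-benzyl-3-{(2R,3S)-2-(ArB-oxy)-3-hydroxy-4-[(4S,5R)-4-(ArA)-2,2-dimethyl-1,3-dioxan-5-yl]pent-4-enoyl}-1,3-oxazolidin-2-one, via dibutylboron Z-enolate 20 (not isolated)
Conditions: Bu2BOTf, Et3N, CH2Cl2, −78 → 0 °C; then 12, −78 → −10 °C; pH 7 buffer, MeOH, H2O2, 0 °C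
Reagents that add atoms: none
Why: Evans syn aldol of an aryloxyacetyl (glycolate-type) imide with a 2-substituted acrolein: the (R)-auxiliary should fix both new centres (future C1 and C1′, syn), the remote dioxane centres having little influence on this reagent-controlled addition.

Step 12
Reactants: 21 second Evans syn aldol adduct
Product: 22 (2S,3S)-2-(ArB-oxy)-4-[(4S,5R)-4-(ArA)-2,2-dimethyl-1,3-dioxan-5-yl]pent-4-ene-1,3-diol
Conditions: LiBH4, MeOH (1 equiv), THF, 0 °C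
Reagents that add atoms: none
Why: Reductive removal of the auxiliary should give the primary alcohol of the side chain (C2′) and return the (R)-oxazolidinone.

Step 13
Reactants: 22 (2S,3S)-2-(ArB-oxy)-4-[(4S,5R)-4-(ArA)-2,2-dimethyl-1,3-dioxan-5-yl]pent-4-ene-1,3-diol
Product: 24 (2S)-2-(ArB-oxy)-2-[(2S,4R,5S)-5-(ArA)-4-(hydroxymethyl)-3-methylideneoxolan-2-yl]ethan-1-ol, via acyclic tetraol 23 (not isolated)
Conditions: CF3CO2H, CH2Cl2/H2O (20:1), 0 °C → rt; aq NaHCO3
Reagents that add atoms: none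
Why: Aqueous acid should hydrolyse the acetonide and ionise the electron-rich benzylic alcohol, the secondary hydroxyl capturing the cation in a five-membered (5-exo-tet type) SN1 cycloetherification as used for 2-aryl oxolane lignans; because this closure is reversible, the aryl group should settle trans to both the hydroxymethyl group and the side chain.

Step 14
Reactants: 24 3-methylideneoxolane diol
Product: 25 (2S,4R,5S)-5-(ArA)-2-[(1S)-1-(ArB-oxy)-2-(TBS-oxy)ethyl]-4-[(TBS-oxy)methyl]-3-methylideneoxolane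
Conditions: t-BuMe2SiCl, imidazole, DMF, rt
Reagents that add atoms: tert-butyldimethylsilyl chloride, CC(C)(C)[Si](C)(C)Cl
Why: Standard silylation of the two primary alcohols so that the alcohol made in step 15 is the only one open to oxidation.

Step 15
Reactants: 25 bis-silylated 3-methylideneoxolane
Product: 27 {(2S,4R,5S)-5-(ArA)-2-[(1S)-1-(ArB-oxy)-2-(TBS-oxy)ethyl]-4-[(TBS-oxy)methyl]oxolan-3-yl}methanol (C3 epimers), via B-alkyl-9-borabicyclononane 26 (not isolated)
Conditions: 9-BBN, THF, rt → 60 °C; then NaBO3·4H2O, H2O, rt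
Reagents that add atoms: sodium perborate, [Na+].[Na+].O[B-]1(O)OO[B-](O)(O)OO1
Why: Anti-Markovnikov hydroboration of the 1,1-disubstituted exocyclic alkene and mild perborate oxidation should give the primary alcohol; the configuration of the new ring CH is irrelevant because it is enolised in step 17.

Step 16
Reactants: 27 oxolan-3-ylmethanol
Product: 28 (2S,4R,5S)-5-(ArA)-2-[(1S)-1-(ArB-oxy)-2-(TBS-oxy)ethyl]-4-[(TBS-oxy)methyl]oxolane-3-carbaldehyde (C3 epimers)
Conditions: Dess–Martin periodinane, NaHCO3, CH2Cl2, 0 °C → rt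
Reagents that add atoms: none
Why: Buffered Dess–Martin oxidation should give the β-alkoxy aldehyde without elimination or silyl loss.

Step 17
Reactants: 28 oxolane-3-carbaldehyde; 29 1-methoxybut-3-en-2-one
Product: 32 (1S,3S,4R,5S)-3-(ArA)-1-[(1S)-1-(ArB-oxy)-2-(TBS-oxy)ethyl]-4-[(TBS-oxy)methyl]-7-methoxy-2-oxaspiro[4.5]dec-6-en-8-one, via pyrrolidine enamine 30 (not isolated), via keto aldehyde 31 (not isolated)
Conditions: pyrrolidine (1.1 equiv), 4 Å molecular sieves, toluene, rt → 50 °C, then evaporation; 29 (2 equiv), MeCN, 0 → 40 °C; then AcOH/NaOAc/H2O, 60 °C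
Reagents that add atoms: none
Why: Condensation gives the exocyclic enamine 30, whose ring carbon adds to the β-carbon of the vinyl ketone (Michael addition, forming the C5–C10 bond and the quaternary centre); hydrolysis gives keto aldehyde 31, and pyrrolidinium acetate then drives aldol condensation of the methoxy-bearing α′-carbon onto the formyl group with loss of water (forming C6=C7). The closest known reaction type is the Stork enamine variant of the Robinson annulation of α-branched aldehydes with vinyl ketones to 4,4-disubstituted cyclohex-2-enones. The carbocycle closes by a 6-(enolexo)-exo-trig aldol addition, and closure through the other α-carbon would give a four-membered ring, so only the 2-methoxy enone can form. The spiro carbon C5 is set in the Michael step by the substrate: the C1 side chain and the C4 silyloxymethyl group both lie on the lower face of the oxolane, so the enone should enter from the upper face, which places the C10 arm cis to the remote C3 aryl group as in the target. The step needs this facial selectivity and survival of the β-alkoxy aldehyde; loss of the ring oxygen from the enamine would be the reverse of a 5-endo-trig closure, with the breaking C–O bond close to the nodal plane of the enamine π system, and the neutral conditions avoid enolate-type elimination.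

Step 18
Reactants: 32 spirocyclic 2-methoxy enone
Product: 34 (1S,3S,4R,5S)-3-(ArA)-1-[(1S)-1-(ArB-oxy)-2-(TBS-oxy)ethyl]-4-[(TBS-oxy)methyl]-7-methoxy-2-oxaspiro[4.5]deca-6,9-dien-8-one, via trimethylsilyl dienol ether 33 (not isolated)
Conditions: LiN(SiMe3)2, Me3SiCl, THF, −78 °C; then Pd(OAc)2 (1.1 equiv), MeCN, rt
Reagents that add atoms: none
Why: Saegusa–Ito dehydrogenation: enolisation can occur only at C9 because C5 is quaternary, and the silyl dienol ether should give a palladium enolate that undergoes β-hydride elimination to the cross-conjugated dienone without touching any stereocentre.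

Step 19
Reactants: 34 fully silylated spirodienone
Product: 35 (1S,3S,4R,5S)-3-(4-hydroxy-3-methoxyphenyl)-4-(hydroxymethyl)-1-{(1S)-2-hydroxy-1-[4-(3-hydroxypropyl)-2-methoxyphenoxy]ethyl}-7-methoxy-2-oxaspiro[4.5]deca-6,9-dien-8-one (CNP0252711.1)
Conditions: Bu4NF/AcOH (1:1, excess), THF, 0 °C → rt
Reagents that add atoms: none
Why: Acetic-acid-buffered fluoride should cleave all four silyl ethers while avoiding strong acid (fragmentation of the spirodienone to a phenol) and free alkoxide or phenoxide (oxa-Michael addition to the dienone, quinone-methide opening of the benzylic ether).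

Compound list
1 | vanillin (4-hydroxy-3-methoxybenzaldehyde) | COc1cc(C=O)ccc1O | starting material
2 | 3-methoxy-4-(triisopropylsilyloxy)benzaldehyde | COc1cc(C=O)ccc1O[Si](C(C)C)(C(C)C)C(C)C | intermediate
3 | (S)-4-benzyl-1,3-oxazolidin-2-one | O=C1N[C@@H](Cc2ccccc2)CO1 | starting material
4 | pent-4-enoyl chloride | C=CCCC(=O)Cl | starting material
5 | (4S)-4-benzyl-3-(pent-4-enoyl)-1,3-oxazolidin-2-one | C=CCCC(=O)N1[C@@H](Cc2ccccc2)COC1=O | intermediate
6 | dibutylboron Z-enolate of 5 | C=CC/C=C(\OB(CCCC)CCCC)N1[C@@H](Cc2ccccc2)COC1=O | intermediate (not isolated)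
7 | (4S)-4-benzyl-3-{(2S)-2-[(S)-hydroxy(ArA)methyl]pent-4-enoyl}-1,3-oxazolidin-2-one | C=CC[C@H](C(=O)N1[C@@H](Cc2ccccc2)COC1=O)[C@H](O)c1ccc(O[Si](C(C)C)(C(C)C)C(C)C)c(OC)c1 | intermediate
8 | (1S,2R)-1-(ArA)-2-(prop-2-en-1-yl)propane-1,3-diol | C=CC[C@H](CO)[C@H](O)c1ccc(O[Si](C(C)C)(C(C)C)C(C)C)c(OC)c1 | intermediate
9 | (4S,5R)-4-(ArA)-2,2-dimethyl-5-(prop-2-en-1-yl)-1,3-dioxane | C=CC[C@@H]1COC(C)(C)O[C@@H]1c1ccc(O[Si](C(C)C)(C(C)C)C(C)C)c(OC)c1 | intermediate
10 | 3-[(4S,5R)-4-(ArA)-2,2-dimethyl-1,3-dioxan-5-yl]propane-1,2-diol (mixture at the new carbinol) | OCC(O)C[C@@H]1COC(C)(C)O[C@@H]1c1ccc(O[Si](C(C)C)(C(C)C)C(C)C)c(OC)c1 | intermediate (not isolated)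
11 | [(4S,5R)-4-(ArA)-2,2-dimethyl-1,3-dioxan-5-yl]acetaldehyde | O=CC[C@@H]1COC(C)(C)O[C@@H]1c1ccc(O[Si](C(C)C)(C(C)C)C(C)C)c(OC)c1 | intermediate
12 | 2-[(4S,5R)-4-(ArA)-2,2-dimethyl-1,3-dioxan-5-yl]prop-2-enal | C=C(C=O)[C@@H]1COC(C)(C)O[C@@H]1c1ccc(O[Si](C(C)C)(C(C)C)C(C)C)c(OC)c1 | intermediate
13 | (R)-4-benzyl-1,3-oxazolidin-2-one | O=C1N[C@H](Cc2ccccc2)CO1 | starting material
14 | bromoacetyl bromide | BrCC(Br)=O | starting material
15 | lithium salt of 13 | [Li+].O=C1[N-][C@H](Cc2ccccc2)CO1 | intermediate (not isolated)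
16 | (4R)-4-benzyl-3-(bromoacetyl)-1,3-oxazolidin-2-one | BrCC(=O)N1[C@H](Cc2ccccc2)COC1=O | intermediate
17 | dihydroconiferyl alcohol (4-(3-hydroxypropyl)-2-methoxyphenol) | COc1cc(CCCO)ccc1O | starting material
18 | (4R)-4-benzyl-3-{[4-(3-hydroxypropyl)-2-methoxyphenoxy]acetyl}-1,3-oxazolidin-2-one | COc1cc(CCCO)ccc1OCC(=O)N1[C@H](Cc2ccccc2)COC1=O | intermediate
19 | (4R)-4-benzyl-3-[(ArB-oxy)acetyl]-1,3-oxazolidin-2-one | COc1cc(CCCO[Si](c2ccccc2)(c2ccccc2)C(C)(C)C)ccc1OCC(=O)N1[C@H](Cc2ccccc2)COC1=O | intermediate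
20 | dibutylboron Z-enolate of 19 | COc1cc(CCCO[Si](c2ccccc2)(c2ccccc2)C(C)(C)C)ccc1O/C=C(\OB(CCCC)CCCC)N1[C@H](Cc2ccccc2)COC1=O | intermediate (not isolated)
21 | (4R)-4-benzyl-3-{(2R,3S)-2-(ArB-oxy)-3-hydroxy-4-[(4S,5R)-4-(ArA)-2,2-dimethyl-1,3-dioxan-5-yl]pent-4-enoyl}-1,3-oxazolidin-2-one | C=C([C@H](O)[C@@H](Oc1ccc(CCCO[Si](c2ccccc2)(c2ccccc2)C(C)(C)C)cc1OC)C(=O)N1[C@H](Cc2ccccc2)COC1=O)[C@@H]1COC(C)(C)O[C@@H]1c1ccc(O[Si](C(C)C)(C(C)C)C(C)C)c(OC)c1 | intermediate
22 | (2S,3S)-2-(ArB-oxy)-4-[(4S,5R)-4-(ArA)-2,2-dimethyl-1,3-dioxan-5-yl]pent-4-ene-1,3-diol | C=C([C@H](O)[C@H](CO)Oc1ccc(CCCO[Si](c2ccccc2)(c2ccccc2)C(C)(C)C)cc1OC)[C@@H]1COC(C)(C)O[C@@H]1c1ccc(O[Si](C(C)C)(C(C)C)C(C)C)c(OC)c1 | intermediate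
23 | (1S,2R,4S,5S)-1-(ArA)-5-(ArB-oxy)-2-(hydroxymethyl)-3-methylidenehexane-1,4,6-triol | C=C([C@H](O)[C@H](CO)Oc1ccc(CCCO[Si](c2ccccc2)(c2ccccc2)C(C)(C)C)cc1OC)[C@H](CO)[C@H](O)c1ccc(O[Si](C(C)C)(C(C)C)C(C)C)c(OC)c1 | intermediate (not isolated)
24 | (2S)-2-(ArB-oxy)-2-[(2S,4R,5S)-5-(ArA)-4-(hydroxymethyl)-3-methylideneoxolan-2-yl]ethan-1-ol | C=C1[C@H](CO)[C@@H](c2ccc(O[Si](C(C)C)(C(C)C)C(C)C)c(OC)c2)O[C@@H]1[C@H](CO)Oc1ccc(CCCO[Si](c2ccccc2)(c2ccccc2)C(C)(C)C)cc1OC | intermediate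
25 | (2S,4R,5S)-5-(ArA)-2-[(1S)-1-(ArB-oxy)-2-(TBS-oxy)ethyl]-4-[(TBS-oxy)methyl]-3-methylideneoxolane | C=C1[C@H](CO[Si](C)(C)C(C)(C)C)[C@@H](c2ccc(O[Si](C(C)C)(C(C)C)C(C)C)c(OC)c2)O[C@@H]1[C@H](CO[Si](C)(C)C(C)(C)C)Oc1ccc(CCCO[Si](c2ccccc2)(c2ccccc2)C(C)(C)C)cc1OC | intermediate
26 | 9-(oxolan-3-ylmethyl)-9-borabicyclo[3.3.1]nonane derived from 25 (C3 epimers) | C(B1C2CCCC1CCC2)C1[C@H](CO[Si](C)(C)C(C)(C)C)[C@@H](c2ccc(O[Si](C(C)C)(C(C)C)C(C)C)c(OC)c2)O[C@@H]1[C@H](CO[Si](C)(C)C(C)(C)C)Oc1ccc(CCCO[Si](c2ccccc2)(c2ccccc2)C(C)(C)C)cc1OC | intermediate (not isolated)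
27 | {(2S,4R,5S)-5-(ArA)-2-[(1S)-1-(ArB-oxy)-2-(TBS-oxy)ethyl]-4-[(TBS-oxy)methyl]oxolan-3-yl}methanol (C3 epimers) | OCC1[C@H](CO[Si](C)(C)C(C)(C)C)[C@@H](c2ccc(O[Si](C(C)C)(C(C)C)C(C)C)c(OC)c2)O[C@@H]1[C@H](CO[Si](C)(C)C(C)(C)C)Oc1ccc(CCCO[Si](c2ccccc2)(c2ccccc2)C(C)(C)C)cc1OC | intermediate
28 | (2S,4R,5S)-5-(ArA)-2-[(1S)-1-(ArB-oxy)-2-(TBS-oxy)ethyl]-4-[(TBS-oxy)methyl]oxolane-3-carbaldehyde (C3 epimers) | O=CC1[C@H](CO[Si](C)(C)C(C)(C)C)[C@@H](c2ccc(O[Si](C(C)C)(C(C)C)C(C)C)c(OC)c2)O[C@@H]1[C@H](CO[Si](C)(C)C(C)(C)C)Oc1ccc(CCCO[Si](c2ccccc2)(c2ccccc2)C(C)(C)C)cc1OC | intermediate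
29 | 1-methoxybut-3-en-2-one | C=CC(=O)COC | starting material
30 | 1-{[(2S,4R,5S)-oxolan-3-ylidene]methyl}pyrrolidine derived from 28 | C1CCN(C1)C=C1[C@H](CO[Si](C)(C)C(C)(C)C)[C@@H](c2ccc(O[Si](C(C)C)(C(C)C)C(C)C)c(OC)c2)O[C@@H]1[C@H](CO[Si](C)(C)C(C)(C)C)Oc1ccc(CCCO[Si](c2ccccc2)(c2ccccc2)C(C)(C)C)cc1OC | intermediate (not isolated)
31 | (2S,3R,4R,5S)-5-(ArA)-2-[(1S)-1-(ArB-oxy)-2-(TBS-oxy)ethyl]-4-[(TBS-oxy)methyl]-3-(4-methoxy-3-oxobutyl)oxolane-3-carbaldehyde | O=C[C@]1(CCC(=O)COC)[C@H](CO[Si](C)(C)C(C)(C)C)[C@@H](c2ccc(O[Si](C(C)C)(C(C)C)C(C)C)c(OC)c2)O[C@@H]1[C@H](CO[Si](C)(C)C(C)(C)C)Oc1ccc(CCCO[Si](c2ccccc2)(c2ccccc2)C(C)(C)C)cc1OC | intermediate (not isolated)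
32 | (1S,3S,4R,5S)-3-(ArA)-1-[(1S)-1-(ArB-oxy)-2-(TBS-oxy)ethyl]-4-[(TBS-oxy)methyl]-7-methoxy-2-oxaspiro[4.5]dec-6-en-8-one | COC1=C[C@]2(CCC1=O)[C@H](CO[Si](C)(C)C(C)(C)C)[C@@H](c1ccc(O[Si](C(C)C)(C(C)C)C(C)C)c(OC)c1)O[C@@H]2[C@H](CO[Si](C)(C)C(C)(C)C)Oc1ccc(CCCO[Si](c2ccccc2)(c2ccccc2)C(C)(C)C)cc1OC | intermediate
33 | 8-(trimethylsilyloxy)-2-oxaspiro[4.5]deca-6,8-diene derived from 32 | COC1=C[C@]2(CC=C1O[Si](C)(C)C)[C@H](CO[Si](C)(C)C(C)(C)C)[C@@H](c1ccc(O[Si](C(C)C)(C(C)C)C(C)C)c(OC)c1)O[C@@H]2[C@H](CO[Si](C)(C)C(C)(C)C)Oc1ccc(CCCO[Si](c2ccccc2)(c2ccccc2)C(C)(C)C)cc1OC | intermediate (not isolated)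
34 | (1S,3S,4R,5S)-3-(ArA)-1-[(1S)-1-(ArB-oxy)-2-(TBS-oxy)ethyl]-4-[(TBS-oxy)methyl]-7-methoxy-2-oxaspiro[4.5]deca-6,9-dien-8-one | COC1=C[C@]2(C=CC1=O)[C@H](CO[Si](C)(C)C(C)(C)C)[C@@H](c1ccc(O[Si](C(C)C)(C(C)C)C(C)C)c(OC)c1)O[C@@H]2[C@H](CO[Si](C)(C)C(C)(C)C)Oc1ccc(CCCO[Si](c2ccccc2)(c2ccccc2)C(C)(C)C)cc1OC | intermediate
35 | (1S,3S,4R,5S)-3-(4-hydroxy-3-methoxyphenyl)-4-(hydroxymethyl)-1-{(1S)-2-hydroxy-1-[4-(3-hydroxypropyl)-2-methoxyphenoxy]ethyl}-7-methoxy-2-oxaspiro[4.5]deca-6,9-dien-8-one | COC1=C[C@]2(C=CC1=O)[C@H](CO)[C@@H](c1ccc(O)c(OC)c1)O[C@@H]2[C@H](CO)Oc1ccc(CCCO)cc1OC | target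

Total step count: 19.
Longest linear sequence: 15 steps (steps 2–7, then 11–19; the arm through step 1 is equally long).

Steps most likely to fail

Step 17. The hindered exocyclic enamine may add to the enone too slowly, so that polymerisation or amine addition consumes 29; it may also add with insufficient facial selectivity, or lose the ring oxygen by β-elimination. The fallback sets out from 28. The aldehyde would be converted into its trimethylsilyl enol ether F1 (Me3SiOTf, Et3N, CH2Cl2, 0 °C). F1 would be joined to 29 in a Lewis-acid-mediated Mukaiyama–Michael addition (Sc(OTf)3 cat., CH2Cl2, −78 °C) and the adduct hydrolysed on work-up to keto aldehyde 31, which is isolated here. A separate aldol condensation (KOH, MeOH, 0 °C) would close the ring, and the route is rejoined at 32.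

Step 13. Ionisation of the benzylic centre may be accompanied by elimination towards a styrene, protonation of the exocyclic alkene, partial loss of silyl groups or incomplete equilibration of the benzylic centre. The fallback sets out from 22 and relies on a para-quinone methide instead of a simple benzylic cation. Selective cleavage of the aryl silyl ether (K2CO3, MeOH, 0 °C) would give the phenol F2. Mild acid (pyridinium p-toluenesulfonate, MeOH/H2O, 40 °C) should then remove the acetonide and convert the para-hydroxybenzylic alcohol into a quinone methide, which the secondary hydroxyl captures by 1,6-addition under thermodynamic control to give the phenolic oxolane diol F3. Phenoxide-selective resilylation (i-Pr3SiCl, DBU, CH2Cl2, 0 °C) returns to 24.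

Step 18. Enolisation and silylation may be incomplete, or the palladium step may stall or attack the electron-rich arenes and silyl ethers. The fallback sets out from 32. The lithium enolate (LiN(SiMe3)2, THF, −78 °C) would be trapped with PhSeCl to give the 9-(phenylselanyl) ketone F4. Oxidation (H2O2, pyridine, CH2Cl2, 0 °C) and syn-elimination of the selenoxide return to 34.

Further compounds
F1 | step 17 | trimethylsilyl enol ether of 28 ({[(2S,4R,5S)-oxolan-3-ylidene]methoxy}trimethylsilane) | C[Si](C)(C)OC=C1[C@H](CO[Si](C)(C)C(C)(C)C)[C@@H](c2ccc(O[Si](C(C)C)(C(C)C)C(C)C)c(OC)c2)O[C@@H]1[C@H](CO[Si](C)(C)C(C)(C)C)Oc1ccc(CCCO[Si](c2ccccc2)(c2ccccc2)C(C)(C)C)cc1OC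
F2 | step 13 | (2S,3S)-2-(ArB-oxy)-4-[(4S,5R)-4-(4-hydroxy-3-methoxyphenyl)-2,2-dimethyl-1,3-dioxan-5-yl]pent-4-ene-1,3-diol | C=C([C@H](O)[C@H](CO)Oc1ccc(CCCO[Si](c2ccccc2)(c2ccccc2)C(C)(C)C)cc1OC)[C@@H]1COC(C)(C)O[C@@H]1c1ccc(O)c(OC)c1
F3 | step 13 | (2S)-2-(ArB-oxy)-2-[(2S,4R,5S)-5-(4-hydroxy-3-methoxyphenyl)-4-(hydroxymethyl)-3-methylideneoxolan-2-yl]ethan-1-ol | C=C1[C@H](CO)[C@@H](c2ccc(O)c(OC)c2)O[C@@H]1[C@H](CO)Oc1ccc(CCCO[Si](c2ccccc2)(c2ccccc2)C(C)(C)C)cc1OC
F4 | step 18 | 9-(phenylselanyl) derivative of 32 (C9 epimers) | COC1=C[C@]2(CC([Se]c3ccccc3)C1=O)[C@H](CO[Si](C)(C)C(C)(C)C)[C@@H](c1ccc(O[Si](C(C)C)(C(C)C)C(C)C)c(OC)c1)O[C@@H]2[C@H](CO[Si](C)(C)C(C)(C)C)Oc1ccc(CCCO[Si](c2ccccc2)(c2ccccc2)C(C)(C)C)cc1OC
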